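**Retrosynthetic overview**
- Chromene numbering (O1, C2(Me2), C3=C4, C4a, C5–C8, C8a) is used for all compounds. The benzene ring carries para-related hydroxyls on C5 and C8, so it is a reduced 1,4-benzoquinone. O8 is ortho to C8a–O1, the ether oxygen bearing C2, and O5 is ortho to C4a, the carbon bearing C4=C3.
- Key disconnection C2–C3 (pyran ring): the target is a constitutional isomer of a monocyclic 1,4-benzoquinone with isopropoxy on C8a and vinyl on C4a. Light moves the isopropyl methine H to O8, C2 bonds to the vinyl terminus C3, and aromatisation gives the pyran ring, the C3=C4 alkene and both free phenols in one reagent-free, protecting-group-free operation.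
- Vinylquinone ⇐ iodoquinone (Stille) ⇐ o-iodophenol (Teuber oxidation at C8) ⇐ phloroglucinol, by C-acylation (C6), O-isopropylation (O1), O-methylation (O7) and iodination (C4a).
- Ring order: the benzene ring is bought with phloroglucinol and taken through the quinone level; the pyran ring is closed last.

Key step: step 7

Remark: the target has no stereocentre and its only non-aromatic C=C lies inside a six-membered ring, so it is achiral and no step needs stereocontrol.

Step 1
Reactants: 1 phloroglucinol; 2 3-phenylpropanoic acid
Product: 3 1-(2,4,6-trihydroxyphenyl)-3-phenylpropan-1-one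
Conditions: BF3·OEt2 (solvent), 85 °C; aq. NaOAc work-up
Reagents that add atoms: none
Why: BF3-promoted Friedel–Crafts C-acylation of the very electron-rich, threefold-symmetric ring should give one monoketone, because the first acyl group, chelated by its two ortho hydroxyls, deactivates the ring towards a second acylation.

Step 2
Reactants: 3 1-(2,4,6-trihydroxyphenyl)-3-phenylpropan-1-one; 4 propan-2-ol
Product: 5 1-(2,6-dihydroxy-4-isopropoxyphenyl)-3-phenylpropan-1-one
Conditions: PPh3 (1.05 equiv), DIAD (1.05 equiv), THF, 0 °C to rt
Reagents that add atoms: none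
Why: Mitsunobu etherification should take the most acidic hydroxyl, the one para to the ketone, because the two ortho hydroxyls are hydrogen-bonded to the carbonyl and one equivalent of reagents limits the reaction to the monoether.

Step 3
Reactants: 5 1-(2,6-dihydroxy-4-isopropoxyphenyl)-3-phenylpropan-1-one
Product: 6 1-(2-hydroxy-4-isopropoxy-6-methoxyphenyl)-3-phenylpropan-1-one
Conditions: Me2SO4 (1.05 equiv), K2CO3 (1.1 equiv), acetone, reflux
Reagents that add atoms: dimethyl sulfate COS(=O)(=O)OC
Why: Williamson-type O-methylation of one of the two equivalent ortho hydroxyls should stop at the monoether, because the remaining hydroxyl is then locked in a strong hydrogen bond to the ketone.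

Step 4
Reactants: 6 1-(2-hydroxy-4-isopropoxy-6-methoxyphenyl)-3-phenylpropan-1-one
Product: 7 1-(2-hydroxy-3-iodo-4-isopropoxy-6-methoxyphenyl)-3-phenylpropan-1-one
Conditions: NIS (1.05 equiv), TFA (cat.), MeCN, 0 °C to rt
Reagents that add atoms: N-iodosuccinimide O=C1CCC(=O)N1I
Why: Electrophilic aromatic iodination should go ortho to the free phenol (C4a), the less hindered open position since the other lies between two alkoxy groups, as is usual for 2-hydroxy-4,6-dialkoxyphenyl ketones.

Step 5
Reactants: 7 1-(2-hydroxy-3-iodo-4-isopropoxy-6-methoxyphenyl)-3-phenylpropan-1-one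
Product: 8 2-iodo-3-isopropoxy-5-methoxy-6-(3-phenylpropanoyl)-1,4-benzoquinone
Conditions: (KSO3)2NO (2.5 equiv), KH2PO4 buffer (pH 6), Aliquat 336 (cat.), CH2Cl2–H2O, 20 °C, dark
Reagents that add atoms: potassium nitrosodisulfonate (Fremy's salt) [O]N(S(=O)(=O)[O-])S(=O)(=O)[O-].[K+].[K+]
Why: In the Teuber oxidation one nitroxyl radical removes the phenolic hydrogen, a second couples at the free para carbon C8, and loss of imidodisulfonate gives the p-quinone, while the iodide, ethers and ketone stay inert and the two-phase medium removes the quinone from water as it forms.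

Step 6
Reactants: 8 2-iodo-3-isopropoxy-5-methoxy-6-(3-phenylpropanoyl)-1,4-benzoquinone; 9 tributyl(vinyl)stannane
Product: 10 3-isopropoxy-5-methoxy-6-(3-phenylpropanoyl)-2-vinyl-1,4-benzoquinone
Conditions: Pd2(dba)3 (2.5 mol%), AsPh3 (10 mol%), CuI (10 mol%), degassed toluene, 40 °C, dark
Reagents that add atoms: none
Why: Stille coupling of a haloquinone (an α-iodo-β-alkoxyenone) runs under neutral conditions that spare the electrophilic acylquinone, and the weakly nucleophilic AsPh3 ligand with CuI allows a low temperature and avoids phosphine addition to the quinone.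

Step 7
Reactants: 10 3-isopropoxy-5-methoxy-6-(3-phenylpropanoyl)-2-vinyl-1,4-benzoquinone
Product: 13 flemistrictin D, via oxyalkyl phenoxyl biradical 11 (not isolated), via chromanyl o-quinone methide 12 (not isolated)
Conditions: hν (blue LEDs, 450 nm), degassed benzene (2 mM), Ar, 20 °C; filtration through SiO2
Reagents that add atoms: none
Why: Proposed new method: excitation of the quinone n,π* band lets the carbonyl oxygen on C8 abstract the tertiary α-oxy hydrogen of the isopropoxy group on the neighbouring C8a through a six-membered 1,5-hydrogen-transfer transition state, which gives biradical 11 (Me2C• on O1 plus a 4-hydroxyphenoxyl radical). In 11 the phenoxyl spin lies on O5, C4a, C6 and C8 and, through the vinyl group, on its terminal carbon C3 but not on C4, so that after intersystem crossing radical–radical coupling (equally describable, after internal electron transfer, as 6π closure of the O1=C2 oxocarbenium/C8a=C4a/C4=C3 triene pushed by the O5 phenolate) joins C2 to C3 and closes the pyran ring in the 6-endo mode to o-quinone methide 12. Proton transfer from C3 to O5, relayed by the phenolic OH groups in solution or by silica gel and driven by aromatisation, then sets the C3=C4 double bond, so that the whole step is a reagent-free, redox-neutral isomerisation that delivers pyran ring, alkene and both free hydroxyls. The closest known reaction types are the intramolecular photoredox reaction of 1,4-quinones, in which 2-alkoxy- and alkoxyalkyl-quinones undergo the same 1,5-hydrogen transfer but then close at oxygen to 1,3-benzodioxoles or cyclic acetals, and the 1,5-H-shift/6π-closure sequence of the tert-amino effect; closure at the carbon end of a neighbouring vinyl group is the new element. No stereocentre is formed. The step needs hydrogen transfer from the isopropyl CH rather than from OCH3 or the acyl side chain, secured by the weakest and most hydridic C–H bond sitting in the six-membered geometry, and closure at C3 rather than at O8, at C4 or by O5 onto the vinyl group, secured because O8 carries the transferred hydrogen and no spin, C4 is a node of the spin distribution, and a dilute, apolar, aprotic medium disfavours the ionic and bimolecular exits.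

**Compound list**
1 | phloroglucinol (benzene-1,3,5-triol) | Oc1cc(O)cc(O)c1 | starting material
2 | 3-phenylpropanoic acid | OC(=O)CCc1ccccc1 | starting material
3 | 1-(2,4,6-trihydroxyphenyl)-3-phenylpropan-1-one | O=C(CCc1ccccc1)c1c(O)cc(O)cc1O | intermediate
4 | propan-2-ol | CC(C)O | starting material
5 | 1-(2,6-dihydroxy-4-isopropoxyphenyl)-3-phenylpropan-1-one | CC(C)Oc1cc(O)c(C(=O)CCc2ccccc2)c(O)c1 | intermediate
6 | 1-(2-hydroxy-4-isopropoxy-6-methoxyphenyl)-3-phenylpropan-1-one | COc1cc(OC(C)C)cc(O)c1C(=O)CCc1ccccc1 | intermediate
7 | 1-(2-hydroxy-3-iodo-4-isopropoxy-6-methoxyphenyl)-3-phenylpropan-1-one | COc1cc(OC(C)C)c(I)c(O)c1C(=O)CCc1ccccc1 | intermediate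
8 | 2-iodo-3-isopropoxy-5-methoxy-6-(3-phenylpropanoyl)-1,4-benzoquinone | COC1=C(C(=O)CCc2ccccc2)C(=O)C(I)=C(OC(C)C)C1=O | intermediate
9 | tributyl(vinyl)stannane | C=C[Sn](CCCC)(CCCC)CCCC | starting material
10 | 3-isopropoxy-5-methoxy-6-(3-phenylpropanoyl)-2-vinyl-1,4-benzoquinone | COC1=C(C(=O)CCc2ccccc2)C(=O)C(C=C)=C(OC(C)C)C1=O | intermediate
11 | biradical: 4-hydroxyphenoxyl radical (O5•, O8–H) bearing Me2C•–O on C8a, vinyl on C4a, acyl on C6 and OMe on C7 | COc1c(O)c(O[C](C)C)c(C=C)c([O])c1C(=O)CCc1ccccc1 | intermediate
12 | 8-hydroxy-7-methoxy-2,2-dimethyl-6-(3-phenylpropanoyl)-2,3-dihydro-5H-chromen-5-one (o-quinone methide, C4=C4a) | COC1=C(C(=O)CCc2ccccc2)C(=O)C2=CCC(C)(C)OC2=C1O | intermediate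
13 | flemistrictin D, 1-(5,8-dihydroxy-7-methoxy-2,2-dimethyl-2H-chromen-6-yl)-3-phenylpropan-1-one (achiral) | COc1c(O)c2c(c(O)c1C(=O)CCc1ccccc1)C=CC(C)(C)O2 | target

**Total step count:** 7. **Longest linear sequence:** 7 steps (1 → 13).

**Steps most likely to fail**

1. Step 7 (Proposed new method).
   - What may go wrong: the photogenerated biradical may collapse at oxygen instead of carbon. The quinone oxygen O5 may photocyclise onto the vinyl group. Hydrogen transfer may come from the acyl side chain. Redox exchange between the product hydroquinone and unreacted quinone may stall conversion.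
   - Fallback (known chemistry, pyran ring built by a different logic): it sets out from 6 and comes back at 13. Boron trichloride (CH2Cl2, −78 to −20 °C) should cleave the isopropyl ether in preference to the methyl ether and give 1-(2,4-dihydroxy-6-methoxyphenyl)-3-phenylpropan-1-one F1. Heating with 3-methylbut-2-enal and catalytic ethylenediammonium diacetate (xylene, reflux) should bring about C-alkylation between the two hydroxyls, loss of water and oxa-6π electrocyclisation onto the non-chelated oxygen. This should give 1-(5-hydroxy-7-methoxy-2,2-dimethyl-2H-chromen-6-yl)-3-phenylpropan-1-one F2. Teuber oxidation at the free C8 should give 7-methoxy-2,2-dimethyl-6-(3-phenylpropanoyl)-2H-chromene-5,8-dione F3, and aqueous sodium dithionite (EtOAc–H2O) should reduce this to 13.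

2. Step 5.
   - What may go wrong: hydrogen abstraction from the strongly hydrogen-bonded, acyl-deactivated phenol may be sluggish, and the activated methoxy group of the acylquinone may be lost by hydrolysis in the aqueous medium.
   - Fallback: it sets out from 7 and comes back at 8, introducing the oxygen at the hydroquinone level and making the quinone without water. Elbs persulfate oxidation (K2S2O8, aq. NaOH, rt) should place a sulfate ester para to the phenolate and give potassium 4-hydroxy-3-iodo-2-isopropoxy-6-methoxy-5-(3-phenylpropanoyl)phenyl sulfate F4. Acid hydrolysis (aq. HCl, warm) should give 1-(2,5-dihydroxy-3-iodo-4-isopropoxy-6-methoxyphenyl)-3-phenylpropan-1-one F5. Silver(I) oxide with Na2SO4 in dry CH2Cl2 (dark) should then give 8.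

3. Step 6.
   - What may go wrong: the Pd(0)/stannane system may reduce the strongly oxidising acylquinone, and the vinylquinone may be lost by thermal dimerisation during the coupling.
   - Fallback: it sets out from 7 and comes back at 10, reversing the order of coupling and oxidation. Suzuki–Miyaura vinylation of the iodophenol with potassium vinyltrifluoroborate (PdCl2(dppf), Cs2CO3, THF–H2O, 70 °C) should give 1-(2-hydroxy-4-isopropoxy-6-methoxy-3-vinylphenyl)-3-phenylpropan-1-one F6. Cobalt–salen-catalysed oxygenation (salcomine, O2, MeCN, rt, dark) of the para-unsubstituted phenol should then give 10.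

**Further compounds**
F1 | step 7 | 1-(2,4-dihydroxy-6-methoxyphenyl)-3-phenylpropan-1-one | COc1cc(O)cc(O)c1C(=O)CCc1ccccc1
F2 | step 7 | 1-(5-hydroxy-7-methoxy-2,2-dimethyl-2H-chromen-6-yl)-3-phenylpropan-1-one | COc1cc2c(c(O)c1C(=O)CCc1ccccc1)C=CC(C)(C)O2
F3 | step 7 | 7-methoxy-2,2-dimethyl-6-(3-phenylpropanoyl)-2H-chromene-5,8-dione | COC1=C(C(=O)CCc2ccccc2)C(=O)C2=C(OC(C)(C)C=C2)C1=O
F4 | step 5 | potassium 4-hydroxy-3-iodo-2-isopropoxy-6-methoxy-5-(3-phenylpropanoyl)phenyl sulfate | COc1c(OS(=O)(=O)[O-])c(OC(C)C)c(I)c(O)c1C(=O)CCc1ccccc1.[K+]
F5 | step 5 | 1-(2,5-dihydroxy-3-iodo-4-isopropoxy-6-methoxyphenyl)-3-phenylpropan-1-one | COc1c(O)c(OC(C)C)c(I)c(O)c1C(=O)CCc1ccccc1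
F6 | step 6 | 1-(2-hydroxy-4-isopropoxy-6-methoxy-3-vinylphenyl)-3-phenylpropan-1-one | COc1cc(OC(C)C)c(C=C)c(O)c1C(=O)CCc1ccccc1
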